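**Retrosynthetic overview**
- Ring D (C1''–C6'') is a para-disubstituted phenol: C1'' is bonded to the C8 methylene and C4'' carries OH. It is therefore the dehydrogenated form of a cyclohex-2-enone with C4''=O, C5''=C6'' and the flavonylmethyl group on sp3 C1''. The plan rests on this equivalence.
- The enone is cut at C1''–C2'' (conjugate addition) and at C5''–C6'' (aldol condensation). The chain C8–CH2–C1''–C6'' becomes a flavone 8-propanal, and C2''–C5'' is methyl vinyl ketone.
- The propanal is cut at C8–CH2, which points to Heck arylation of allyl alcohol with 8-iodoapigenin trimethyl ether. The iodide comes from apigenin by O-methylation and C8 iodination.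
- Rings A, C and B arrive intact with apigenin. Ring D is the only ring built (step 4); it is aromatised in step 5, and the three methyl ethers are cleaved last (step 6).

Key step: step 4

Remark: the target has no stereocentre. C1'' is a stereocentre only in the non-aromatic ring D precursors, is carried as the racemate, and disappears on aromatisation.

**Route**

Step 1
Reactants: 1 apigenin
Product: 2 5,7-dimethoxy-2-(4-methoxyphenyl)chromen-4-one (apigenin trimethyl ether)
Conditions: Me2SO4 (6 equiv), K2CO3 (8 equiv), acetone, reflux
Reagents that add atoms: dimethyl sulfate, COS(=O)(=O)OC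
Why: Williamson-type O-methylation of all three phenols, in which the chelated 5-OH reacts last and so calls for excess reagent and long reflux, while the weak carbonate base keeps alkylation on oxygen and away from C6 and C8.

Step 2
Reactants: 2 apigenin trimethyl ether
Product: 3 8-iodo-5,7-dimethoxy-2-(4-methoxyphenyl)chromen-4-one
Conditions: NIS (1.05 equiv), DMF, rt to 60 °C, dark
Reagents that add atoms: N-iodosuccinimide, O=C1CCC(=O)N1I
Why: Electrophilic aromatic iodination, in which ring A with its three oxygen donors is the most nucleophilic ring, C8 (between one methoxy group and the tied-back ring oxygen O1) reacts ahead of C6 (wedged between two methoxy groups) in 5,7-dialkoxyflavones, and one equivalent of reagent limits a second iodination.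

Step 3
Reactants: 3 8-iodoapigenin trimethyl ether; 4 allyl alcohol (2.5 equiv)
Product: 5 3-[5,7-dimethoxy-2-(4-methoxyphenyl)-4-oxochromen-8-yl]propanal
Conditions: Pd(OAc)2 (5 mol %), Bu4NCl (1 equiv), NaHCO3 (2.5 equiv), DMF, 50 °C, Ar
Reagents that add atoms: allyl alcohol, C=CCO (compound 4)
Why: Heck arylation of an allylic alcohol under Jeffery conditions, in which the aryl group goes to the terminal alkene carbon, palladium walks to the carbinol carbon by β-hydride elimination and re-addition and releases the aldehyde, and the trisubstituted donor-flanked C2=C3 bond of the flavone does not compete as an alkene partner.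

Step 4
Reactants: 5 flavone 8-propanal; 6 methyl vinyl ketone (1.3 equiv)
Product: 10 5,7-dimethoxy-2-(4-methoxyphenyl)-8-[(4-oxocyclohex-2-en-1-yl)methyl]chromen-4-one (racemic), via pyrrolidine enamine 7 (not isolated), via keto aldehyde 8 (not isolated), via aldol 9 (not isolated)
Conditions: pyrrolidine (1.05 equiv), 4 Å MS, toluene, rt; 6, 0 °C to rt; then AcOH–NaOAc–H2O, reflux
Reagents that add atoms: methyl vinyl ketone, CC(=O)C=C (compound 6); in the intermediates only: pyrrolidine, C1CCNC1 (in 7), and water, O (aldehyde oxygen of 8, hydroxyl oxygen of 9)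
Why: Pyrrolidine condenses with the only aldehyde to give the E-enamine 7, whose β-carbon (the future C1'') adds to the CH2 terminus of 6 and forms C1''–C2'', after which the buffer hydrolyses the adduct to the 1,5-keto aldehyde 8 and gives the amine back. Pyrrolidinium acetate then enolises the methyl ketone, its CH3 carbon (C5'') attacks the aldehyde carbon (C6'') to give aldol 9, and E1cB loss of water delivers the conjugated enone 10. The closest known reaction type is the Stork enamine variant of the Robinson annulation, by which aldehydes and methyl vinyl ketone give 4-substituted cyclohex-2-enones. Ring D closes in the favoured 6-(enolendo)-exo-trig mode, both enol carbons C4'' and C5'' ending inside the new ring, whereas the other enolisable positions of 8 (C3'' onto C6'', or C1'' onto C4'') could only close four-membered rings. C1'' arises with no controlling element and is racemic, the carbinol centre of 9 is lost on dehydration, and C1'' becomes sp2 in step 5. The step needs a single Michael addition and no self-aldol, which is secured because the preformed enamine leaves no free aldehyde during C–C bond formation, the α-branched adduct is a much poorer donor, the flavone has no enolisable C–H and its C2 is deactivated toward the single equivalent of amine by the donor ring B, and closure in acetate buffer avoids the hot alkali that would open ring C.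

Step 5
Reactants: 10 enone
Product: 12 8-(4-hydroxybenzyl)-5,7-dimethoxy-2-(4-methoxyphenyl)chromen-4-one, via cross-conjugated dienone 11 (not isolated)
Conditions: Pd(OCOCF3)2 (5 mol %), 2-(dimethylamino)pyridine (10 mol %), TsOH·H2O (20 mol %), O2 (1 atm), DMSO, 80 °C
Reagents that add atoms: none
Why: Palladium-catalysed aerobic dehydrogenation of a cyclohexenone, in which a divalent palladium enolate forms at C3'', β-hydride elimination from C2'' gives dienone 11, the hydrogen on C1'' lets 11 tautomerise at once to the phenol, O2 reoxidises zerovalent palladium, and the fully unsaturated flavone and its methyl ethers have nothing to lose.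

Step 6
Reactants: 12 ring D phenol trimethyl ether
Product: 13 5,7-dihydroxy-8-(4-hydroxybenzyl)-2-(4-hydroxyphenyl)chromen-4-one (target, CNP0257058.0)
Conditions: BBr3 (10 equiv), CH2Cl2, −78 °C to rt; then ice–water
Reagents that add atoms: none
Why: Lewis-acid cleavage of aryl methyl ethers, bromide attacking the methyl carbon of each boron-complexed ether, run anhydrous and no warmer than room temperature so that ring C cannot open, a Wessely–Moser shift of the benzyl group from C8 to C6 is not expected, and the diarylmethane C–C bonds stay intact.

**Compound list**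
1 | apigenin, 5,7-dihydroxy-2-(4-hydroxyphenyl)chromen-4-one | O=c1cc(-c2ccc(O)cc2)oc2cc(O)cc(O)c12 | starting material
2 | 5,7-dimethoxy-2-(4-methoxyphenyl)chromen-4-one | COc1ccc(cc1)-c1cc(=O)c2c(OC)cc(OC)cc2o1 | intermediate
3 | 8-iodo-5,7-dimethoxy-2-(4-methoxyphenyl)chromen-4-one | COc1ccc(cc1)-c1cc(=O)c2c(OC)cc(OC)c(I)c2o1 | intermediate
4 | allyl alcohol | C=CCO | starting material
5 | 3-[5,7-dimethoxy-2-(4-methoxyphenyl)-4-oxochromen-8-yl]propanal | COc1ccc(cc1)-c1cc(=O)c2c(OC)cc(OC)c(CCC=O)c2o1 | intermediate
6 | methyl vinyl ketone | CC(=O)C=C | starting material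
7 | 5,7-dimethoxy-2-(4-methoxyphenyl)-8-[(E)-3-(pyrrolidin-1-yl)prop-2-enyl]chromen-4-one | COc1ccc(cc1)-c1cc(=O)c2c(OC)cc(OC)c(C/C=C/N3CCCC3)c2o1 | intermediate (not isolated)
8 | 2-{[5,7-dimethoxy-2-(4-methoxyphenyl)-4-oxochromen-8-yl]methyl}-5-oxohexanal (racemic) | COc1ccc(cc1)-c1cc(=O)c2c(OC)cc(OC)c(CC(C=O)CCC(C)=O)c2o1 | intermediate (not isolated)
9 | 8-[(2-hydroxy-4-oxocyclohexyl)methyl]-5,7-dimethoxy-2-(4-methoxyphenyl)chromen-4-one (racemic, mixture of diastereomers) | COc1ccc(cc1)-c1cc(=O)c2c(OC)cc(OC)c(CC3CCC(=O)CC3O)c2o1 | intermediate (not isolated)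
10 | 5,7-dimethoxy-2-(4-methoxyphenyl)-8-[(4-oxocyclohex-2-en-1-yl)methyl]chromen-4-one (racemic) | COc1ccc(cc1)-c1cc(=O)c2c(OC)cc(OC)c(CC3CCC(=O)C=C3)c2o1 | intermediate
11 | 5,7-dimethoxy-2-(4-methoxyphenyl)-8-[(4-oxocyclohexa-2,5-dien-1-yl)methyl]chromen-4-one | COc1ccc(cc1)-c1cc(=O)c2c(OC)cc(OC)c(CC3C=CC(=O)C=C3)c2o1 | intermediate (not isolated)
12 | 8-(4-hydroxybenzyl)-5,7-dimethoxy-2-(4-methoxyphenyl)chromen-4-one | COc1ccc(cc1)-c1cc(=O)c2c(OC)cc(OC)c(Cc3ccc(O)cc3)c2o1 | intermediate
13 | 5,7-dihydroxy-8-(4-hydroxybenzyl)-2-(4-hydroxyphenyl)chromen-4-one | O=c1cc(-c2ccc(O)cc2)oc2c(Cc3ccc(O)cc3)c(O)cc(O)c12 | target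

**Totals**
Total step count: 6. Longest linear sequence: 6 steps, from apigenin.

**Steps most likely to fail**

Step 4. Several processes may interfere:
- the unbranched aldehyde may condense with itself through its own enamine;
- the adduct may take up a second molecule of enone;
- methyl vinyl ketone may polymerise;
- the amine may add at C2 and open ring C.

The fallback runs from 5 back to 10 and reverses the polarity of the conjugate addition. Compound 5 is α-methylenated by Mannich condensation and elimination (37 % aqueous CH2O, pyrrolidine and propionic acid at 10 mol % each, iPrOH, 45 °C) to the 2-substituted acrolein F1. tert-Butyl acetoacetate then adds as a stabilised donor (DBU 10 mol %, CH2Cl2, 0 °C to rt) to give the formyl β-keto ester F2. TsOH in toluene at 90 °C cleaves and decarboxylates the tert-butyl ester to leave 8, which closes ring D by the same C5''–C6'' aldol condensation to 10. In this variant C2'' stems from formaldehyde and C3''–C5'' from the acetoacetate, and no aldehyde enamine has to meet an enone.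

Step 3. Oxidative addition and insertion may be slow at the electron-rich C8–I bond flanked by 7-OMe and O1. Reductive loss of iodine, insertion at the internal alkene carbon, or a chain walk that stops at the allylic alcohol stage could then compete.

The fallback runs from 3 back to 5 and replaces the Heck reaction by a B-alkyl Suzuki–Miyaura coupling. Acrolein diethyl acetal is hydroborated with 9-BBN-H (THF, 0 °C to rt) to the B-alkylborane F3. This is coupled in the same flask with 3 (PdCl2(dppf) 5 mol %, aqueous K3PO4, DMF–THF, 60 °C) to the diethyl acetal F4. Treatment with 1 M HCl in THF at rt then frees aldehyde 5. The hydroboration fixes the chain terminus, and the aldehyde stays masked during the coupling.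

Step 6. The 7-OMe group next to the benzyl substituent may resist cleavage. Forcing the Lewis acid, together with the acid it liberates, may protonate ring A at C8 and so detach or shift the 4-hydroxybenzyl group.

The fallback runs from 12 back to 13 and is a staged deprotection that ends under basic conditions. BCl3 (3 equiv, CH2Cl2, −20 to 0 °C) removes only the 5-O-methyl group, through the chelate with the C4 carbonyl, to give the 5-phenol F5. NaSEt (10 equiv, DMF, 130 °C, then dilute HCl) takes the 7- and 4'-methyl groups by SN2 attack at carbon, both aryloxide leaving groups being conjugated with C4=O. No strong acid then meets the free 5,7-dihydroxy-8-benzyl array.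

**Further compounds**
F1 | step 4 | 2-{[5,7-dimethoxy-2-(4-methoxyphenyl)-4-oxochromen-8-yl]methyl}prop-2-enal | COc1ccc(cc1)-c1cc(=O)c2c(OC)cc(OC)c(CC(=C)C=O)c2o1
F2 | step 4 | tert-butyl 2-acetyl-4-formyl-5-[5,7-dimethoxy-2-(4-methoxyphenyl)-4-oxochromen-8-yl]pentanoate (racemic, mixture of diastereomers) | COc1ccc(cc1)-c1cc(=O)c2c(OC)cc(OC)c(CC(C=O)CC(C(C)=O)C(=O)OC(C)(C)C)c2o1
F3 | step 3 | 9-(3,3-diethoxypropyl)-9-borabicyclo[3.3.1]nonane | CCOC(CCB1C2CCCC1CCC2)OCC
F4 | step 3 | 8-(3,3-diethoxypropyl)-5,7-dimethoxy-2-(4-methoxyphenyl)chromen-4-one | COc1ccc(cc1)-c1cc(=O)c2c(OC)cc(OC)c(CCC(OCC)OCC)c2o1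
F5 | step 6 | 5-hydroxy-8-(4-hydroxybenzyl)-7-methoxy-2-(4-methoxyphenyl)chromen-4-one | COc1ccc(cc1)-c1cc(=O)c2c(O)cc(OC)c(Cc3ccc(O)cc3)c2o1
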